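A leftover comes first: 0.0126 M of incoming ligand covers two exchanges on 0.00630 M of complex, less than the 0.018 M charged, so starting complex stays over.

the same everywhere: time 2.0 min

| charge | starting complex | incoming ligand | remark |
|---|---|---|---|
| dawn | 0.018 M | 0.0126 M (fed, over 1.5 min) | all else is in the flask from the start; the feed brings no volume worth counting |
| summer | 0.018 M | 0.0126 M | everything together at the start |
| spring | 0.018 M (fed, over 1.5 min) | 0.0126 M | all else is in the flask from the start; the feed brings no volume worth counting |

    starting complex + incoming ligand ⇌ leaving ligand + complex with one exchanged (K1 = 3.4, k1 = 9.5 M⁻¹ s⁻¹)
    complex with one exchanged + incoming ligand ⇌ leaving ligand + complex with two exchanged (K2 = 110, k2 = 20 M⁻¹ s⁻¹)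
    complex with two exchanged + incoming ligand ⇌ leaving ligand + complex with three exchanged (K3 = 0.87, k3 = 3.7 M⁻¹ s⁻¹)
    starting complex ⇌ dormant form (K4 = 0.32, k4 = 0.027 s⁻¹)
    leaving ligand + complex with one exchanged → side product (k5 = 1.3 M⁻¹ s⁻¹)
    complex with one exchanged ⇌ isomer of the product (K6 = 0.53, k6 = 0.0095 s⁻¹)

- the best flask by share of complex with one exchanged in complex with one exchanged plus complex with two exchanged; "all alike" if 1.5 percentage points covers them all (dawn / summer / spring / all alike)
- share of complex with one exchanged in complex with one exchanged plus complex with two exchanged at the end, dawn
- share of complex with one exchanged in complex with one exchanged plus complex with two exchanged at the end, summer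
- share of complex with one exchanged in complex with one exchanged plus complex with two exchanged at the end, spring

1. Dividing the second exchange by the first cancels both free ligands. This leaves a swap, a disproportionation: two complexes with one exchanged ⇌ starting complex + complex with two exchanged, with constant 32.4. Once both exchanges have balanced, the ratio c(starting complex)·c(complex with two exchanged)/c(complex with one exchanged)² equals this constant at any level of the free ligands, so we freeze it.

2. The second exchange lies further right than the first, so we put the ligand charge into complex with two exchanged, two ligands to each: c(complex with two exchanged) = 0.00630 M.

3. The remaining complex divides between starting complex and dormant form, so c(starting complex) = 0.00886 M.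

4. The swap balance then gives c(complex with one exchanged) = 0.00131 M. The swap share is 17.3%: the share of complex with one exchanged once the swap has balanced.

5. The second way counts forward steps. Complex with one exchanged stops rising when c(complex with one exchanged) is 0.475 times c(starting complex). The same ligand balance gives 0.00449 M of it, 0.00405 M of complex with two exchanged, and a share of 52.6%.

6. The two ways part, and we must find which one cheats. We take c(leaving ligand) at the ligand charge of 0.0126 M; the back step of the first exchange alone then halves complex with one exchanged in 0.328 min, which is short against 2.0 min. So the forward count cheats, and for summer we commit to the swap share. Dawn and spring have 0.500 min after their feeds, which is 1.52 of those half-lives, and we expect dawn, where ligand is still entering up to 1.5 min, to lie above the swap share.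

7. The forecast says 22% for dawn, 20% for summer and 18% for spring, best dawn, holding that “By two minutes the reversible exchanges should have largely relaxed towards a common equilibrium”. Its summer figure is higher than our swap share.

The flask gives 24.0% in dawn, 15.4% in summer and 16.5% in spring, so dawn is best and the forecast held within its tolerance. Summer lies 1.9 percentage points under the swap share. At the asked time in summer, the relaxation half-lives of the first and second exchanges, each by its step alone, are 0.108 min and 0.465 min, both short against 2.0 min. Yet the swap ratio in summer stands at 55.5, above the constant 32.4, and complex with one exchanged is made at 0.800 of the rate at which it is used up. For a neighbour of summer charged with 0.072 M of starting complex, the swap share comes to 33.1%, and that flask gives 36.2%, with 0.00264 M of complex with two exchanged against the 0.00630 M we put in.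

The constants used here are made up, and the outcome is calculated.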